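The naphthazarin core is cut between ring A (C1–C4, with the side chain on C2) and ring B at the bonds C1–C8a and C4–C4a. Because C8a and C4a each sit next to an oxygen-bearing carbon (C8 and C5), ring B corresponds to the symmetrical 3,6-dimethoxybenzyne and ring A to a 3-substituted furan. A single fluoride-triggered aryne [4+2] cycloaddition forms both bonds and closes ring A as a 1,4-oxygen-bridged dihydronaphthalene, with no regiochemical question. The precursors are an ortho-silyl aryl triflate and a furan that already carries the (R)-carbinol as its isobutyrate together with the prenyl group, so only bridge opening, quinone formation and demethylation follow.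

Key step: step 7

Remark 1: the target SMILES is the 2-methylpropanoate ester of shikonin (isobutyrylshikonin, not an isobutyl ether); the naphthazarin is drawn as one of its rapidly equilibrating tautomers.
Remark 2: building blocks whose atoms remain in the target are numbered as starting materials; auxiliary reagents are given by name and SMILES at their step.
Remark 3: (+)-Ipc2B(allyl) (Ipc = isopinocampheyl) is taken as the commercial salt-free pentane solution.

Step 1
Reactants: 1 3-furaldehyde; 2 (+)-B-allyldiisopinocampheylborane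
Product: 4 (R)-1-(furan-3-yl)but-3-en-1-ol, via borinate ester 3 (not isolated)
Conditions: (+)-Ipc2B(allyl) (1 M in pentane, 1.2 equiv), Et2O, −78 °C; then 3 M NaOH, 30% H2O2, 0 °C to rt
Reagents that add atoms: (+)-B-allyldiisopinocampheylborane (2), SMILES C=CCB([C@H]1C[C@H]2C[C@@H]([C@@H]1C)C2(C)C)[C@H]1C[C@H]2C[C@@H]([C@@H]1C)C2(C)C
Why: Brown asymmetric allylboration: the allyl group is delivered through a closed chair transition state in which the isopinocampheyl groups of the (−)-α-pinene-derived reagent leave one carbonyl face open, the sense that converts aryl aldehydes into (R)-1-arylbut-3-en-1-ols, so this step should set the only stereocentre of the target as (R).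

Step 2
Reactants: 4 (R)-1-(furan-3-yl)but-3-en-1-ol; 5 isobutyryl chloride
Product: 6 (R)-1-(furan-3-yl)but-3-en-1-yl 2-methylpropanoate
Conditions: i-PrCOCl (1.2 equiv), Et3N (1.5 equiv), DMAP (5 mol %), CH2Cl2, 0 °C to rt
Reagents that add atoms: isobutyryl chloride (5), SMILES CC(C)C(Cl)=O
Why: DMAP-catalysed O-acylation with an acid chloride leaves the C–O bond at the stereocentre intact, so the configuration is retained, and the basic medium avoids ionisation of the furylic carbinol.

Step 3
Reactants: 6 (R)-1-(furan-3-yl)but-3-en-1-yl 2-methylpropanoate; 7 2-methyl-2-butene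
Product: 8 (R)-1-(furan-3-yl)-4-methylpent-3-en-1-yl 2-methylpropanoate
Conditions: second-generation Grubbs catalyst RuCl2(=CHPh)(H2IMes)(PCy3) (3 mol %), 2-methyl-2-butene (large excess), CH2Cl2, 40 °C, sealed tube
Reagents that add atoms: 2-methyl-2-butene (7), SMILES CC=C(C)C
Why: Olefin cross-metathesis exchanges the terminal methylene for an isopropylidene group with loss of propene, a detour taken because prenyl metal reagents attack aldehydes through their γ-carbon; the aromatic furan, the ester and the stereocentre are inert to the ruthenium carbene.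

Step 4
Reactants: 9 2,5-dimethoxyphenol
Product: 10 2,5-dimethoxyphenyl N-isopropylcarbamate
Conditions: i-PrNCO (1.5 equiv), Et3N (0.2 equiv), CH2Cl2, rt
Reagents that add atoms: isopropyl isocyanate, SMILES CC(C)N=C=O
Why: Base-catalysed addition of the phenol to the isocyanate (O-carbamoylation) installs a strong director for ortho-metalation that can later be removed under mild base.

Step 5
Reactants: 10 2,5-dimethoxyphenyl N-isopropylcarbamate
Product: 14 3,6-dimethoxy-2-(trimethylsilyl)phenyl N-isopropylcarbamate, via N-silyl carbamate 11 (not isolated), via aryllithium 12 (not isolated), via bis-silyl carbamate 13 (not isolated)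
Conditions: TBSOTf (1.1 equiv), TMEDA (1.1 equiv), Et2O, 0 °C to rt; then TMEDA (2 equiv), n-BuLi (2 equiv), −78 °C; then TMSCl (3.5 equiv), −78 °C to rt; aq. NaHSO4
Reagents that add atoms: chlorotrimethylsilane, SMILES C[Si](C)(C)Cl
Why: Directed ortho-metalation: once the N–H is masked in the flask by N-silylation, n-BuLi/TMEDA should lithiate the only ring position flanked by both the O-carbamate and a methoxy group, TMSCl traps the aryllithium, and the N–Si bond is hydrolysed on acidic work-up.

Step 6
Reactants: 14 3,6-dimethoxy-2-(trimethylsilyl)phenyl N-isopropylcarbamate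
Product: 16 3,6-dimethoxy-2-(trimethylsilyl)phenyl trifluoromethanesulfonate, via silyl phenol 15 (not isolated)
Conditions: DBU (1.5 equiv), Et2NH (1.2 equiv), MeCN, 40 °C; then PhNTf2 (1.5 equiv), rt
Reagents that add atoms: N-phenylbis(trifluoromethanesulfonimide), SMILES O=S(=O)(N(c1ccccc1)S(=O)(=O)C(F)(F)F)C(F)(F)F
Why: DBU induces E1cB loss of isopropyl isocyanate from the N-monoalkyl carbamate (scavenged by Et2NH as a urea) and the phenoxide is O-triflated in the same flask by PhNTf2, conditions mild enough to keep the aryl C–Si bond.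

Step 7
Reactants: 16 3,6-dimethoxy-2-(trimethylsilyl)phenyl trifluoromethanesulfonate; 8 (R)-1-(furan-3-yl)-4-methylpent-3-en-1-yl 2-methylpropanoate
Product: 18 (R)-1-(5,8-dimethoxy-1,4-dihydro-1,4-epoxynaphthalen-2-yl)-4-methylpent-3-en-1-yl 2-methylpropanoate (both bridge diastereomers), via 3,6-dimethoxybenzyne 17 (not isolated)
Conditions: 16 (1.3 equiv), CsF (3 equiv), MeCN, rt
Reagents that add atoms: none
Why: Attack of fluoride on the trimethylsilyl group triggers 1,2-elimination of triflate and releases 3,6-dimethoxybenzyne 17, whose strained π bond adds across C2 and C5 of the furan in a concerted [4+2] cycloaddition; the closest known reaction type is the aryne–furan Diels–Alder reaction, well established for this aryne. Ring A is closed by this intermolecular cycloaddition, C1–C8a and C4–C4a forming together to give the six-membered ring in its 1,4-oxygen-bridged form. The two bridgehead carbons become stereogenic without control from the remote (R)-carbinol, but both diastereomers are carried on because these centres vanish on aromatisation, and the side-chain stereocentre is not involved. Regiochemistry does not arise, since the aryne has a methoxy group beside each aryne carbon and either orientation of the furan gives the same constitution. The selectivity needed is chemoselectivity for the furan diene over an ene or [2+2] reaction at the prenyl alkene, which the much higher reactivity of furan towards arynes should secure, while the neutral fluoride medium leaves the ester untouched.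

Step 8
Reactants: 18 (R)-1-(5,8-dimethoxy-1,4-dihydro-1,4-epoxynaphthalen-2-yl)-4-methylpent-3-en-1-yl 2-methylpropanoate
Product: 21 (R)-1-(5,8-dimethoxy-1,4-dioxo-1,4-dihydronaphthalen-2-yl)-4-methylpent-3-en-1-yl 2-methylpropanoate, via 2-substituted 1-naphthol 19 (not isolated), via 3-substituted 1-naphthol 20 (not isolated)
Conditions: TsOH·H2O (0.1 equiv), acetone, 0 °C to rt; then aq. KH2PO4, ON(SO3K)2 (2.5 equiv), 0 °C to rt
Reagents that add atoms: potassium nitrosodisulfonate (Fremy's salt), SMILES [K+].[K+].[O]N(S(=O)(=O)[O-])S(=O)(=O)[O-]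
Why: Acid isomerisation of the 1,4-epoxy-1,4-dihydronaphthalene (protonation of the bridge oxygen, C–O cleavage to a cation stabilised by the neighbouring methoxy-substituted ring, loss of the bridgehead proton) gives two regioisomeric 1-naphthols, and Teuber oxidation with Fremy's salt should oxygenate the free para position of each, so both converge on one 1,4-quinone.

Step 9
Reactants: 21 (R)-1-(5,8-dimethoxy-1,4-dioxo-1,4-dihydronaphthalen-2-yl)-4-methylpent-3-en-1-yl 2-methylpropanoate
Product: 23 (R)-1-(5,8-dihydroxy-1,4-dioxo-1,4-dihydronaphthalen-2-yl)-4-methylpent-3-en-1-yl 2-methylpropanoate (isobutyrylshikonin; target), via diquinone 22 (not isolated)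
Conditions: AgO (4 equiv), 6 M HNO3, acetone, rt, 10 min; then aq. Na2S2O4 (1.1 equiv), EtOAc/H2O, 0 °C
Reagents that add atoms: water, SMILES O
Why: Oxidative demethylation of the para-dimethoxy ring with AgO in HNO3 (hydroquinone dimethyl ether to quinone, water supplying the new oxygen atoms) gives the naphthalene-1,4,5,8-tetraone, a strong oxidant that one equivalent of dithionite should reduce selectively to the naphthazarin without touching the ester, the alkene or the stereocentre.

Compound list
1 | 3-furaldehyde (furan-3-carbaldehyde) | O=Cc1ccoc1 | starting material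
2 | (+)-B-allyldiisopinocampheylborane, the enantiomer made from (−)-α-pinene | C=CCB([C@H]1C[C@H]2C[C@@H]([C@@H]1C)C2(C)C)[C@H]1C[C@H]2C[C@@H]([C@@H]1C)C2(C)C | starting material
3 | (R)-1-(furan-3-yl)but-3-en-1-yl diisopinocampheylborinate | C=CC[C@@H](OB([C@H]1C[C@H]2C[C@@H]([C@@H]1C)C2(C)C)[C@H]1C[C@H]2C[C@@H]([C@@H]1C)C2(C)C)c1ccoc1 | intermediate
4 | (R)-1-(furan-3-yl)but-3-en-1-ol | C=CC[C@@H](O)c1ccoc1 | intermediate
5 | isobutyryl chloride | CC(C)C(Cl)=O | starting material
6 | (R)-1-(furan-3-yl)but-3-en-1-yl 2-methylpropanoate | C=CC[C@@H](OC(=O)C(C)C)c1ccoc1 | intermediate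
7 | 2-methyl-2-butene | CC=C(C)C | starting material
8 | (R)-1-(furan-3-yl)-4-methylpent-3-en-1-yl 2-methylpropanoate | CC(C)=CC[C@@H](OC(=O)C(C)C)c1ccoc1 | intermediate
9 | 2,5-dimethoxyphenol | COc1ccc(OC)c(O)c1 | starting material
10 | 2,5-dimethoxyphenyl N-isopropylcarbamate | COc1ccc(OC)c(OC(=O)NC(C)C)c1 | intermediate
11 | 2,5-dimethoxyphenyl N-(tert-butyldimethylsilyl)-N-isopropylcarbamate | COc1ccc(OC)c(OC(=O)N(C(C)C)[Si](C)(C)C(C)(C)C)c1 | intermediate
12 | 6-lithio derivative of 11 (lithium between the carbamate and a methoxy group) | [Li]c1c(OC)ccc(OC)c1OC(=O)N(C(C)C)[Si](C)(C)C(C)(C)C | intermediate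
13 | 3,6-dimethoxy-2-(trimethylsilyl)phenyl N-(tert-butyldimethylsilyl)-N-isopropylcarbamate | COc1ccc(OC)c([Si](C)(C)C)c1OC(=O)N(C(C)C)[Si](C)(C)C(C)(C)C | intermediate
14 | 3,6-dimethoxy-2-(trimethylsilyl)phenyl N-isopropylcarbamate | COc1ccc(OC)c([Si](C)(C)C)c1OC(=O)NC(C)C | intermediate
15 | 3,6-dimethoxy-2-(trimethylsilyl)phenol (present as its DBU salt) | COc1ccc(OC)c([Si](C)(C)C)c1O | intermediate
16 | 3,6-dimethoxy-2-(trimethylsilyl)phenyl trifluoromethanesulfonate | COc1ccc(OC)c([Si](C)(C)C)c1OS(=O)(=O)C(F)(F)F | intermediate
17 | 3,6-dimethoxybenzyne | COC1=CC=C(OC)C#C1 | intermediate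
18 | (R)-1-(5,8-dimethoxy-1,4-dihydro-1,4-epoxynaphthalen-2-yl)-4-methylpent-3-en-1-yl 2-methylpropanoate, mixture of the two bridge diastereomers | CC(C)=CC[C@@H](OC(=O)C(C)C)C1=CC2OC1c1c(OC)ccc(OC)c12 | intermediate
19 | (R)-1-(1-hydroxy-5,8-dimethoxynaphthalen-2-yl)-4-methylpent-3-en-1-yl 2-methylpropanoate | CC(C)=CC[C@@H](OC(=O)C(C)C)c1ccc2c(OC)ccc(OC)c2c1O | intermediate
20 | (R)-1-(4-hydroxy-5,8-dimethoxynaphthalen-2-yl)-4-methylpent-3-en-1-yl 2-methylpropanoate | CC(C)=CC[C@@H](OC(=O)C(C)C)c1cc(O)c2c(OC)ccc(OC)c2c1 | intermediate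
21 | (R)-1-(5,8-dimethoxy-1,4-dioxo-1,4-dihydronaphthalen-2-yl)-4-methylpent-3-en-1-yl 2-methylpropanoate | CC(C)=CC[C@@H](OC(=O)C(C)C)C1=CC(=O)c2c(OC)ccc(OC)c2C1=O | intermediate
22 | (R)-4-methyl-1-(1,4,5,8-tetraoxo-1,4,5,8-tetrahydronaphthalen-2-yl)pent-3-en-1-yl 2-methylpropanoate | CC(C)=CC[C@@H](OC(=O)C(C)C)C1=CC(=O)C2=C(C1=O)C(=O)C=CC2=O | intermediate
23 | (R)-1-(5,8-dihydroxy-1,4-dioxo-1,4-dihydronaphthalen-2-yl)-4-methylpent-3-en-1-yl 2-methylpropanoate (isobutyrylshikonin) | CC(C)=CC[C@@H](OC(=O)C(C)C)C1=CC(=O)c2c(O)ccc(O)c2C1=O | target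

Total step count: 9 steps.
Longest linear sequence: 6 steps (steps 1, 2, 3, 7, 8, 9; the branch through steps 4, 5, 6 is equally long).

Steps most likely to fail

Step 9. Two processes are at risk. The two quinone carbonyls deactivate the dimethoxy ring, so the oxidation may stall while the oxidant starts to attack the prenyl alkene. Any excess of dithionite also reduces the naphthazarin to its hydroquinone, from which the benzylic isobutyrate can be expelled. The fallback sets out from 21 and comes back to the route at 23. Reductive acetylation (Zn dust, Ac2O, NaOAc, rt) should give (R)-1-(1,4-diacetoxy-5,8-dimethoxynaphthalen-2-yl)-4-methylpent-3-en-1-yl 2-methylpropanoate F1, in which the dimethoxy ring is now the most electron-rich part. Oxidative demethylation with (NH4)2Ce(NO3)6 in aqueous MeCN at 0 °C should then give (R)-1-(1,4-diacetoxy-5,8-dioxo-5,8-dihydronaphthalen-2-yl)-4-methylpent-3-en-1-yl 2-methylpropanoate F2. Brief methanolysis (catalytic K2CO3, MeOH, 0 °C) should remove the two aryl acetates, which are far more labile than the hindered alkyl isobutyrate. The naphthazarin released is the ring-swapped tautomer of 23 and therefore identical with it.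

Step 8. Acid may ionise the allylic, later benzylic, isobutyrate during bridge opening, which would erode the configuration or let the cation be captured by the alkene. The more hindered naphthol may also be oxygenated at its ortho instead of its para position. The fallback sets out from 18 and comes back to the route at 21. Isomerisation under neutral conditions with [RuCl2(CO)3]2 (5 mol %) in ClCH2CH2Cl at 60 °C opens the bridge by metal insertion into a bridgehead C–O bond, not through a free carbocation, and should give the naphthols 19 and 20. These are isolated under argon and oxygenated with Co(salen) and O2 in DMF, a para-selective phenol-to-quinone oxidation, to reach 21. No compound outside the list is made (F0).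

Step 7. The aryne may be diverted into an ene or [2+2] reaction with the electron-rich prenyl alkene, which would consume the chiral furan without closing ring A. The fallback sets out from 6 (with 16) and comes back to the route at 21. The allyl ester 6, whose monosubstituted alkene is a poor ene partner, is treated with 16 and CsF in MeCN to give (R)-1-(5,8-dimethoxy-1,4-dihydro-1,4-epoxynaphthalen-2-yl)but-3-en-1-yl 2-methylpropanoate F3. Treatment as in step 8 passes through (R)-1-(1-hydroxy-5,8-dimethoxynaphthalen-2-yl)but-3-en-1-yl 2-methylpropanoate F4 and (R)-1-(4-hydroxy-5,8-dimethoxynaphthalen-2-yl)but-3-en-1-yl 2-methylpropanoate F5 to (R)-1-(5,8-dimethoxy-1,4-dioxo-1,4-dihydronaphthalen-2-yl)but-3-en-1-yl 2-methylpropanoate F6. Metathesis is postponed to this quinone because the strained bridged alkene of F3 would itself undergo ring-opening metathesis. Cross-metathesis of F6 with 2-methyl-2-butene 7 (second-generation Grubbs catalyst, CH2Cl2, 40 °C) then installs the prenyl group and gives 21.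

Further compounds
F1 | step 9 | (R)-1-(1,4-diacetoxy-5,8-dimethoxynaphthalen-2-yl)-4-methylpent-3-en-1-yl 2-methylpropanoate | CC(C)=CC[C@@H](OC(=O)C(C)C)c1cc(OC(C)=O)c2c(OC)ccc(OC)c2c1OC(C)=O
F2 | step 9 | (R)-1-(1,4-diacetoxy-5,8-dioxo-5,8-dihydronaphthalen-2-yl)-4-methylpent-3-en-1-yl 2-methylpropanoate | CC(C)=CC[C@@H](OC(=O)C(C)C)c1cc(OC(C)=O)c2C(=O)C=CC(=O)c2c1OC(C)=O
F0 | step 8 | none | none
F3 | step 7 | (R)-1-(5,8-dimethoxy-1,4-dihydro-1,4-epoxynaphthalen-2-yl)but-3-en-1-yl 2-methylpropanoate (both bridge diastereomers) | C=CC[C@@H](OC(=O)C(C)C)C1=CC2OC1c1c(OC)ccc(OC)c12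
F4 | step 7 | (R)-1-(1-hydroxy-5,8-dimethoxynaphthalen-2-yl)but-3-en-1-yl 2-methylpropanoate | C=CC[C@@H](OC(=O)C(C)C)c1ccc2c(OC)ccc(OC)c2c1O
F5 | step 7 | (R)-1-(4-hydroxy-5,8-dimethoxynaphthalen-2-yl)but-3-en-1-yl 2-methylpropanoate | C=CC[C@@H](OC(=O)C(C)C)c1cc(O)c2c(OC)ccc(OC)c2c1
F6 | step 7 | (R)-1-(5,8-dimethoxy-1,4-dioxo-1,4-dihydronaphthalen-2-yl)but-3-en-1-yl 2-methylpropanoate | C=CC[C@@H](OC(=O)C(C)C)C1=CC(=O)c2c(OC)ccc(OC)c2C1=O
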